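The isoflavan is disconnected at C3–C4. The feature exploited is that O2' of ring B sits ortho to C1', so it can be tied to C4 as a benzyl ether. This places the future C3 and a C4–H bond five atoms apart. The precursor is therefore a ring-B aryldiazoacetate whose O2' carries the prenylated, silyl- and pivalate-protected ring-A benzyl group. A chiral dirhodium carboxylate converts it in one operation into a cis-2-aryl-2,3-dihydrobenzofuran-3-carboxylate, forming C3–C4, a sacrificial furan ring and both stereocentres. The tether then masks O2' while ring C closes at O1, is cleaved reductively to leave C4H2, and frees O2' for the chromene.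

Key step: step 7

Assumption: Rh2(S-PTTL)4, dirhodium tetrakis[N-phthaloyl-(S)-tert-leucinate], is taken to give the (2R,3S)-cis product, as it does with simpler 2-(benzyloxy)phenyl diazoacetates. If the first run shows the opposite sense, the catalyst from (R)-tert-leucine is used instead.
Numbering: isoflavan numbering (O1, C2, C3, C4, ring A C5–C8, ring B primed) is used for the atoms of all intermediates.

Step 1
Reactants: 1 methyl 2-(2,4-dihydroxyphenyl)acetate
Product: 2 methyl 2-[2-hydroxy-4-(triisopropylsilyloxy)phenyl]acetate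
Conditions: TIPSCl (1.0 equiv), imidazole, CH2Cl2/DMF, −10 → 0 °C
Reagents that add atoms: triisopropylsilyl chloride, CC(C)[Si](Cl)(C(C)C)C(C)C
Why: Phenol silylation under steric control: the bulky chlorosilane should take the open 4-OH, because the 2-OH is flanked by the CH2CO2Me arm and hydrogen-bonded to its carbonyl.

Step 2
Reactants: 3 5-bromo-2,4-dihydroxybenzaldehyde
Product: 5 4-bromo-2-formyl-5-(triisopropylsilyloxy)phenyl pivalate, via 4-O-TIPS bromosalicylaldehyde 4 (not isolated)
Conditions: TIPSCl (1.05 equiv), Et3N, CH2Cl2, 0 °C; then PivCl, Et3N, DMAP (cat.), 0 °C → rt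
Reagents that add atoms: triisopropylsilyl chloride, CC(C)[Si](Cl)(C(C)C)C(C)C; pivaloyl chloride, CC(C)(C)C(=O)Cl
Why: One-pot phenol silylation then DMAP-catalysed acylation: the acidic 4-OH para to the aldehyde reacts first because the 2-OH is locked in a hydrogen bond to the formyl group, and the 2-OH is then capped as a pivalate, preferred to a small acyl group because it resists acyl migration, phenoxide exchange and DBU in steps 4 to 6 yet falls to hydride in step 8.

Step 3
Reactants: 5 4-bromo-2-formyl-5-(triisopropylsilyloxy)phenyl pivalate; 6 tributyl(3-methylbut-2-en-1-yl)stannane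
Product: 7 2-formyl-4-(3-methylbut-2-en-1-yl)-5-(triisopropylsilyloxy)phenyl pivalate
Conditions: Pd(PPh3)4 (5 mol %), toluene (degassed), 100 °C
Reagents that add atoms: none
Why: Stille coupling: zerovalent palladium inserts into the C–Br bond, the allyl group is transferred from tin and reductive elimination at the less hindered allyl terminus should give the linear prenyl arene under neutral conditions that spare aldehyde, pivalate and silyl ether.

Step 4
Reactants: 7 2-formyl-4-(3-methylbut-2-en-1-yl)-5-(triisopropylsilyloxy)phenyl pivalate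
Product: 8 2-(hydroxymethyl)-4-(3-methylbut-2-en-1-yl)-5-(triisopropylsilyloxy)phenyl pivalate
Conditions: NaBH4, CeCl3·7H2O, MeOH/THF, −40 → −20 °C; aq. NH4Cl
Reagents that add atoms: none
Why: Luche reduction: cerium-activated hydride delivery is fast at low temperature in an almost neutral medium, so the new benzylic oxygen is protonated at once and neither pivaloyl migration to it nor the o-quinone methide over-reduction that would follow should set in.

Step 5
Reactants: 2 methyl 2-[2-hydroxy-4-(triisopropylsilyloxy)phenyl]acetate; 8 2-(hydroxymethyl)-4-(3-methylbut-2-en-1-yl)-5-(triisopropylsilyloxy)phenyl pivalate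
Product: 9 methyl 2-[2-{[2-(pivaloyloxy)-5-(3-methylbut-2-en-1-yl)-4-(triisopropylsilyloxy)phenyl]methoxy}-4-(triisopropylsilyloxy)phenyl]acetate
Conditions: PPh3, DIAD, THF, 0 °C → rt
Reagents that add atoms: none
Why: Mitsunobu etherification: the primary benzylic alcohol is activated as its oxyphosphonium salt and displaced by the only free phenol (O2' of ring B) under neutral conditions, which avoids both an unstable electron-rich benzyl halide and a basic phenoxide that could attack the aryl ester.

Step 6
Reactants: 9 methyl 2-[2-{[2-(pivaloyloxy)-5-(3-methylbut-2-en-1-yl)-4-(triisopropylsilyloxy)phenyl]methoxy}-4-(triisopropylsilyloxy)phenyl]acetate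
Product: 10 methyl 2-diazo-2-[2-{[2-(pivaloyloxy)-5-(3-methylbut-2-en-1-yl)-4-(triisopropylsilyloxy)phenyl]methoxy}-4-(triisopropylsilyloxy)phenyl]acetate
Conditions: p-ABSA, DBU, MeCN (dry), 0 °C → rt
Reagents that add atoms: 4-acetamidobenzenesulfonyl azide (p-ABSA), CC(=O)Nc1ccc(cc1)S(=O)(=O)N=[N+]=[N-]
Why: Regitz diazo transfer: DBU deprotonates the doubly activated ArCH2CO2Me position, the enolate attacks the terminal nitrogen of the sulfonyl azide and collapse of the triazene releases the sulfonamide, while the hindered pivalate and the TIPS ethers tolerate anhydrous DBU.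

Step 7
Reactants: 10 methyl 2-diazo-2-[2-{[2-(pivaloyloxy)-5-(3-methylbut-2-en-1-yl)-4-(triisopropylsilyloxy)phenyl]methoxy}-4-(triisopropylsilyloxy)phenyl]acetate
Product: 11 methyl (2R,3S)-2-[2-(pivaloyloxy)-5-(3-methylbut-2-en-1-yl)-4-(triisopropylsilyloxy)phenyl]-6-(triisopropylsilyloxy)-2,3-dihydrobenzofuran-3-carboxylate (cis)
Conditions: Rh2(S-PTTL)4 (2 mol %), 4 Å MS, toluene, slow addition of 10, −60 → −40 °C
Reagents that add atoms: none
Why: The diazo carbon of 10 binds an axial site of the dirhodium core, N2 leaves, and the donor/acceptor rhodium carbene inserts into one hydrogen of the O2'–CH2 group through a concerted but asynchronous three-centre transition state with hydride-transfer character. The closest known reaction type is the enantioselective dirhodium-carboxylate-catalysed intramolecular C–H insertion of methyl 2-(benzyloxy)phenyl diazoacetates to cis-2-aryl-2,3-dihydrobenzofuran-3-carboxylates, of which 10 is only a more substituted member. The dihydrofuran ring closes in the 1,5-insertion mode, that is through a five-membered cyclic array in which the carbene carbon (future C3) bonds to the ether carbon (future C4). C3 is set by the phthalimide wall of the (S)-tert-leucinate ligands, which leaves one carbene face open, and C4 by the choice between the two enantiotopic benzylic hydrogens, made so that ring A points away from that wall and ends cis to the ester under kinetic control. The step needs site selectivity for this C–H bond over the prenyl alkene, the allylic and isopropyl C–H bonds and the pivalate; this is secured because only the O–CH2 group can reach the carbene through a five-membered array, it is activated by O2' and by oxygenated ring A, and the trisubstituted alkene is both remote and too hindered for a donor/acceptor carbene. Low temperature and a neutral work-up keep the epimerisable cis ester intact.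

Step 8
Reactants: 11 methyl (2R,3S)-2-[2-(pivaloyloxy)-5-(3-methylbut-2-en-1-yl)-4-(triisopropylsilyloxy)phenyl]-6-(triisopropylsilyloxy)-2,3-dihydrobenzofuran-3-carboxylate
Product: 12 2-[(2R,3R)-3-(hydroxymethyl)-6-(triisopropylsilyloxy)-2,3-dihydrobenzofuran-2-yl]-4-(3-methylbut-2-en-1-yl)-5-(triisopropylsilyloxy)phenol
Conditions: LiAlH4 (4 equiv), THF, −40 → 0 °C; aq. Rochelle salt
Reagents that add atoms: none
Why: Hydride reduction of esters: LiAlH4 adds to the methyl ester faster than it deprotonates C3, so the cis relationship is kept, and the same reagent cleaves the aryl pivalate, exposing in one operation the C2 alcohol and the O1 phenol (the C3 descriptor changes from S to R only through the priority change from CO2Me to CH2OH).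

Step 9
Reactants: 12 2-[(2R,3R)-3-(hydroxymethyl)-6-(triisopropylsilyloxy)-2,3-dihydrobenzofuran-2-yl]-4-(3-methylbut-2-en-1-yl)-5-(triisopropylsilyloxy)phenol
Product: 13 (6aR,11aR)-2-(3-methylbut-2-en-1-yl)-3,9-bis(triisopropylsilyloxy)pterocarpan (cis-fused)
Conditions: PPh3, DIAD, THF (0.02 M), 0 °C → rt
Reagents that add atoms: none
Why: Intramolecular Mitsunobu etherification: the O1 phenol displaces the activated primary C2 oxygen in a 6-exo-tet closure of ring C that touches no stereocentre, is geometrically easy only for the cis isomer, and cannot involve O2' because that oxygen is still locked in the furan ring.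

Step 10
Reactants: 13 (6aR,11aR)-2-(3-methylbut-2-en-1-yl)-3,9-bis(triisopropylsilyloxy)pterocarpan
Product: 14 2-[(3R)-6-(3-methylbut-2-en-1-yl)-7-(triisopropylsilyloxy)chroman-3-yl]-5-(triisopropylsilyloxy)phenol
Conditions: Et3SiH (10 equiv), BF3·OEt2 (1.5 equiv), CH2Cl2, −78 → −40 °C; aq. NaHCO3
Reagents that add atoms: none
Why: Ionic hydrogenation of a benzylic ether (Lewis acid plus silane): BF3 ionises only the C4–O2' bond, whose cation is stabilised by O1 (ortho) and O7 (para), and excess Et3SiH traps it as C4H2, the aprotic acid and low temperature being chosen in place of catalytic hydrogenolysis to spare the prenyl alkene, the TIPS ethers and C3–H.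

Step 11
Reactants: 14 2-[(3R)-6-(3-methylbut-2-en-1-yl)-7-(triisopropylsilyloxy)chroman-3-yl]-5-(triisopropylsilyloxy)phenol; 15 3-chloro-3-methylbut-1-yne
Product: 16 (3R)-3-[2-(2-methylbut-3-yn-2-yloxy)-4-(triisopropylsilyloxy)phenyl]-6-(3-methylbut-2-en-1-yl)-7-(triisopropylsilyloxy)chroman
Conditions: 15 (2 equiv), DBU, CuCl2·2H2O (1 mol %), MeCN, 0 °C
Reagents that add atoms: none
Why: Copper-catalysed O-propargylation of a phenol with a tertiary propargylic chloride: the copper acetylide ionises to an allenylidene-type electrophile that is captured by the only free phenoxide, O2', under conditions mild enough for the aryl TIPS ethers.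

Step 12
Reactants: 16 (3R)-3-[2-(2-methylbut-3-yn-2-yloxy)-4-(triisopropylsilyloxy)phenyl]-6-(3-methylbut-2-en-1-yl)-7-(triisopropylsilyloxy)chroman
Product: 18 2,2-dimethyl-8-[(3R)-6-(3-methylbut-2-en-1-yl)-7-(triisopropylsilyloxy)chroman-3-yl]-5-(triisopropylsilyloxy)-2H-chromene, via allenylphenol 17 (not isolated)
Conditions: N,N-diethylaniline, 160 °C
Reagents that add atoms: none
Why: Aromatic propargyl Claisen rearrangement followed by tautomerisation, 1,5-hydrogen shift and oxa-6π electrocyclisation: of the two positions ortho to O2' only C3' bears hydrogen (C1' carries the chroman), so the dimethylpyran can fuse only across C2'–C3'.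

Step 13
Reactants: 18 2,2-dimethyl-8-[(3R)-6-(3-methylbut-2-en-1-yl)-7-(triisopropylsilyloxy)chroman-3-yl]-5-(triisopropylsilyloxy)-2H-chromene
Product: 19 8-[(3R)-7-hydroxy-6-(3-methylbut-2-en-1-yl)chroman-3-yl]-2,2-dimethyl-2H-chromen-5-ol (CNP0332706.1)
Conditions: TBAF (2.5 equiv), AcOH (2.5 equiv), THF, 0 °C
Reagents that add atoms: none
Why: Fluoride-mediated desilylation: the strong Si–F bond drives cleavage of both aryl TIPS ethers, and the acetic acid buffer keeps the medium mild for the o-prenylphenol and the chromene.

Compound list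
1 | methyl 2-(2,4-dihydroxyphenyl)acetate | COC(=O)Cc1ccc(O)cc1O | starting material
2 | methyl 2-[2-hydroxy-4-(triisopropylsilyloxy)phenyl]acetate | COC(=O)Cc1ccc(O[Si](C(C)C)(C(C)C)C(C)C)cc1O | intermediate
3 | 5-bromo-2,4-dihydroxybenzaldehyde | O=Cc1cc(Br)c(O)cc1O | starting material
4 | 5-bromo-2-hydroxy-4-(triisopropylsilyloxy)benzaldehyde | O=Cc1cc(Br)c(O[Si](C(C)C)(C(C)C)C(C)C)cc1O | intermediate
5 | 4-bromo-2-formyl-5-(triisopropylsilyloxy)phenyl pivalate | O=Cc1cc(Br)c(O[Si](C(C)C)(C(C)C)C(C)C)cc1OC(=O)C(C)(C)C | intermediate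
6 | tributyl(3-methylbut-2-en-1-yl)stannane | CCCC[Sn](CCCC)(CCCC)CC=C(C)C | starting material
7 | 2-formyl-4-(3-methylbut-2-en-1-yl)-5-(triisopropylsilyloxy)phenyl pivalate | O=Cc1cc(CC=C(C)C)c(O[Si](C(C)C)(C(C)C)C(C)C)cc1OC(=O)C(C)(C)C | intermediate
8 | 2-(hydroxymethyl)-4-(3-methylbut-2-en-1-yl)-5-(triisopropylsilyloxy)phenyl pivalate | OCc1cc(CC=C(C)C)c(O[Si](C(C)C)(C(C)C)C(C)C)cc1OC(=O)C(C)(C)C | intermediate
9 | methyl 2-[2-(ring-A benzyloxy)-4-(triisopropylsilyloxy)phenyl]acetate, ring A = 2-pivaloyloxy-5-prenyl-4-(triisopropylsilyloxy)phenyl | COC(=O)Cc1ccc(O[Si](C(C)C)(C(C)C)C(C)C)cc1OCc1cc(CC=C(C)C)c(O[Si](C(C)C)(C(C)C)C(C)C)cc1OC(=O)C(C)(C)C | intermediate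
10 | methyl 2-diazo-2-[2-(ring-A benzyloxy)-4-(triisopropylsilyloxy)phenyl]acetate (key-step precursor) | COC(=O)C(=[N+]=[N-])c1ccc(O[Si](C(C)C)(C(C)C)C(C)C)cc1OCc1cc(CC=C(C)C)c(O[Si](C(C)C)(C(C)C)C(C)C)cc1OC(=O)C(C)(C)C | intermediate
11 | methyl (2R,3S)-cis-2-(ring-A aryl)-6-(triisopropylsilyloxy)-2,3-dihydrobenzofuran-3-carboxylate (key-step product) | COC(=O)[C@H]1c2ccc(O[Si](C(C)C)(C(C)C)C(C)C)cc2O[C@H]1c1cc(CC=C(C)C)c(O[Si](C(C)C)(C(C)C)C(C)C)cc1OC(=O)C(C)(C)C | intermediate
12 | 2-[(2R,3R)-3-(hydroxymethyl)-6-(triisopropylsilyloxy)-2,3-dihydrobenzofuran-2-yl]-4-prenyl-5-(triisopropylsilyloxy)phenol | OC[C@H]1c2ccc(O[Si](C(C)C)(C(C)C)C(C)C)cc2O[C@H]1c1cc(CC=C(C)C)c(O[Si](C(C)C)(C(C)C)C(C)C)cc1O | intermediate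
13 | (6aR,11aR)-2-prenyl-3,9-bis(triisopropylsilyloxy)pterocarpan | C1[C@H]2c3ccc(O[Si](C(C)C)(C(C)C)C(C)C)cc3O[C@H]2c2cc(CC=C(C)C)c(O[Si](C(C)C)(C(C)C)C(C)C)cc2O1 | intermediate
14 | (3R)-2'-hydroxy-6-prenyl-7,4'-bis(triisopropylsilyloxy)isoflavan | C1[C@@H](c2ccc(O[Si](C(C)C)(C(C)C)C(C)C)cc2O)Cc2cc(CC=C(C)C)c(O[Si](C(C)C)(C(C)C)C(C)C)cc2O1 | intermediate
15 | 3-chloro-3-methylbut-1-yne | CC(C)(Cl)C#C | starting material
16 | (3R)-2'-(1,1-dimethylpropargyloxy)-6-prenyl-7,4'-bis(triisopropylsilyloxy)isoflavan | C1[C@@H](c2ccc(O[Si](C(C)C)(C(C)C)C(C)C)cc2OC(C)(C)C#C)Cc2cc(CC=C(C)C)c(O[Si](C(C)C)(C(C)C)C(C)C)cc2O1 | intermediate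
17 | (3R)-2'-hydroxy-3'-(3-methylbuta-1,2-dienyl)-6-prenyl-7,4'-bis(triisopropylsilyloxy)isoflavan | C1[C@@H](c2ccc(O[Si](C(C)C)(C(C)C)C(C)C)c(C=C=C(C)C)c2O)Cc2cc(CC=C(C)C)c(O[Si](C(C)C)(C(C)C)C(C)C)cc2O1 | intermediate
18 | bis-TIPS ether of the target, (3R) | C1[C@@H](c2ccc(O[Si](C(C)C)(C(C)C)C(C)C)c3c2OC(C)(C)C=C3)Cc2cc(CC=C(C)C)c(O[Si](C(C)C)(C(C)C)C(C)C)cc2O1 | intermediate
19 | 8-[(3R)-7-hydroxy-6-(3-methylbut-2-en-1-yl)chroman-3-yl]-2,2-dimethyl-2H-chromen-5-ol | CC(C)=CCc1cc2c(cc1O)OC[C@@H](c1ccc(O)c3c1OC(C)(C)C=C3)C2 | target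

Total step count: 13. Longest linear sequence: 12 steps (3 to 19, steps 2 to 13).

Steps most likely to fail

Step 7. The ortho-pivaloyloxy group on ring A may change how the benzyl ether sits in the chiral pocket. This would lead to poor facial selectivity and a weaker cis preference. Fallback: the absolute configuration is secured by separating diastereomers rather than by the catalyst.
- Material of insufficient enantiopurity is carried through steps 8 to 10. The trans isomer is removed at the ring-C closure.
- The fallback sets out from phenol 14, whose free O2'–H lies next to C3.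
- Acylation with (1S)-camphanic chloride (Et3N, DMAP, CH2Cl2, 0 °C) should give the (3R)-isoflavan camphanate F1 and the (3S)-isoflavan camphanate F2.
- These are separated by chromatography or crystallisation.
- Methanolysis of F1 (K2CO3, MeOH/THF, 0 °C) comes back to 14 as a single enantiomer, and the route resumes at step 11.

Step 10. The C4 cation may lose H3 to give an isoflav-3-ene, and re-protonation of that alkene would erode the configuration at C3. The acid released may also protonate the prenyl alkene. Fallback: the cationic cleavage is replaced by single-electron reductive cleavage of the benzyl aryl ether.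
- The fallback sets out from 13 and uses lithium 4,4'-di-tert-butylbiphenylide in THF at −78 °C, followed by an NH4Cl quench.
- The radical anion should expel the O2' phenoxide, and the benzylic anion is protonated to C4H2.
- No cation forms and no acid is present. Isolated alkenes and silyl ethers tolerate the reagent.
- The fallback comes back to the route at 14. No new compound arises (F0).

Step 12. The sigmatropic shift into C3', which is crowded by the 4'-OTIPS group, may be sluggish. Thermal loss of the propargyl group as the enyne could then compete. Fallback: the pyran is built by a formal [3+3] annulation instead of a rearrangement.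
- The fallback sets out from phenol 14 and bypasses 16.
- Condensation with 3-methylbut-2-enal (PhB(OH)2, AcOH, toluene, reflux with water removal) should ortho-hydroxyalkylate C3'. It then gives an o-quinone methide that closes by oxa-6π electrocyclisation.
- The fallback comes back to the route at 18. No new compound arises (F0).

Further compounds
F1 | step 7 | (1S,4R)-camphanate of (3R)-14 at O2' | C1[C@@H](c2ccc(O[Si](C(C)C)(C(C)C)C(C)C)cc2OC(=O)[C@@]23CC[C@@](C)(C(=O)O2)C3(C)C)Cc2cc(CC=C(C)C)c(O[Si](C(C)C)(C(C)C)C(C)C)cc2O1
F2 | step 7 | (1S,4R)-camphanate of the (3S)-enantiomer of 14 at O2' | C1[C@H](c2ccc(O[Si](C(C)C)(C(C)C)C(C)C)cc2OC(=O)[C@@]23CC[C@@](C)(C(=O)O2)C3(C)C)Cc2cc(CC=C(C)C)c(O[Si](C(C)C)(C(C)C)C(C)C)cc2O1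
F0 | step 10 | none | none
F0 | step 12 | none | none
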